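Compound numbers refer to the steps and to the compound list after them.

## Analysis of the target

The target is a flavan: a chroman (ring A fused to the dihydropyran ring C) that carries a 2,4-dihydroxyphenyl group (ring B) on C2. Ring A is a phloroglucinol unit whose three oxygens are all different (O1 in the pyran, a free hydroxyl at C5, a methyl ether at C7), and it bears a prenyl group at C8, so C6 is its only C–H. C2 is the only stereocentre and is (S); with no hydroxyl, carbonyl or second stereocentre on C3 or C4 to relay from, it has to be set by absolute control. C2 is also the fragile point, because it is benzylic to a ring with oxygens ortho and para to it and carries an aryloxy leaving group, so acid or phenoxide formation on ring B can open the C2–O1 bond and racemise it. The prenyl double bond excludes heterogeneous hydrogenation and hydrogenolytic deprotection and tolerates little acid, and the free phenols oxidise easily. The difficulty is therefore to place four oxygen functions and the prenyl group regiochemically and to build ring C around a labile stereocentre without strong acid. The plan rests on one feature of ring A: C8 is occupied by the prenyl group, so C4a is the only position ortho to O1 that can be a C–H in an open precursor, and it lies ortho to the C5 oxygen and para to the C7 methoxy group; a two-carbon unit attached through C2 and O1 can therefore close ring C only by bonding to C4a.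

## Retrosynthetic reasoning

**O–acyl bonds of 17.** The three phenols of 18 are released last from the tripivalate 17. Acyl protection is deliberate: it makes ring B electron-poor in every step in which C2 could ionise, and it is removed by mild transesterification, which leaves the prenyl group and the C2–O1 bond alone.

**C3–C4 saturation (17 to 16).** 17 is traced back to the 2H-chromene 16 by removing two hydrogens from C3 and C4. The forward step must distinguish the cis-disubstituted styrenic alkene from the trisubstituted prenyl alkene and must not cleave the allylic, benzylic C2–O1 bond, which calls for a metal-free hydrogen transfer that is sensitive to alkene substitution.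

**C4–C4a (16 to 15, the key disconnection).** Cutting C4–C4a opens ring C to the aryl propargyl ether 15. The cut is made here because C4a needs no handle (a C–H bond suffices), because C8 is blocked so no regioisomer can form, and because none of the bonds to C2 is made or broken. The alkyne delivers C3 and C4 one oxidation level above the target, which costs the reduction above. The forward reaction has to be a 6-endo ring closure that is faster than any pathway through a cation at C2 or through a sigmatropic shift.

**O1–C2 (15 to 9 and 14).** The ether bond is cut to the ring A phenol 9 and the ring B propargylic ester 14. C2 is created here, in an intermolecular C–O bond formation under a chiral copper catalyst. That reaction runs through a planar copper allenylidene, so racemic 14 is enough and no stereocentre has to be carried into the coupling. The pivalate at the C5 oxygen of 9 is kept so that the phenol oxygen, not a ring carbon, is alkylated.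

**C2–C3 (14 to 11 and 12).** The propargylic ester comes from addition of the alkynyl Grignard reagent 12 to the aldehyde 11, itself the dipivalate of 10. The alkoxide 13 is acylated in the flask with the same acyl group that sits on the ring. If the ortho acyl group shifts to the alkoxide, acylation of the freed phenoxide gives the same 14, so the shift is harmless.

**C8–prenyl bond (9 back to 1).** Direct C-prenylation of 1 is not used: its most nucleophilic carbon lies between the two hydroxyls, and O-alkylation and double alkylation compete. Instead the aryl–CH2 bond is made from the aryllithium 5 and 4. 5 is generated from 3 by directed metalation at the one carbon flanked by two coordinating oxygens, with the third oxygen carried as a bulky silyl ether. This gives 6, in which the prenyl group sits between the future O1 and the methoxy group. The silyl ether is then exchanged for the pivalate (6 to 8 via 7) and the acetal is removed to give 9. 3 comes from 1 by monosilylation (2) and acetal formation; 1 is symmetric, so neither step has a regiochemical issue.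

## Alternatives that were turned down

**Alternative 1:** Ring C is cut at C3–C4 and O1–C2 at once. Chroman A1 would come from the ring A ortho-hydroxybenzyl alcohol A2 and the ring B hydroxystyrene A3: a chiral BINOL-derived phosphoric acid dehydrates A2 to its ortho-quinone methide and steers an oxa-[4+2] cycloaddition with A3.
- For: two bonds, the ring and C2 are made in one convergent step, and the chroman oxidation level is reached directly. On bond economy and on steps after ring closure it is stronger than the chosen plan.
- Against: the methide carbon (the future C4) carries no substituent. Asymmetric versions of this cycloaddition rely on an aryl or alkyl group there to tame the quinone methide and to give the catalyst a steric handle; an unsubstituted one oligomerises readily and offers little facial bias.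
- Against: the new stereocentre in A1 is a doubly oxygen-activated benzylic ether formed in the presence of a Brønsted acid, so reversible ionisation can erode it. In A2 a free phenol sits ortho to the prenyl group under acid, and A2 needs an extra carbon placed regioselectively on a crowded ring.
- Comparison: the chosen route pays one reduction step but creates C2 under basic conditions and never exposes an electron-rich ring B next to C2 to acid.

**Alternative 2:** Ring C is cut at C4–C4a and O1–C8a. Chroman A4 would come from the ring A aryl iodide A5 and the enantioenriched 2-aryloxetane A6 under Pd(OAc)2, a phosphine, norbornene and Cs2CO3: the aryl–norbornyl palladacycle opens the oxetane at its CH2 and, after norbornene extrusion, the alkoxide closes the aryl ether.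
- For: the stereocentre is brought in ready-made and is not touched, the chroman forms directly without acid, and the C8 prenyl group is the ortho substituent such relays need. In convergence it matches the chosen plan, and in the safety of C2 during ring closure it is stronger.
- Against: opening a four-membered ether with a palladacycle is far less favourable than opening an epoxide. An electron-rich 2-aryloxetane also tends to open at its benzylic C–O bond, which would give the wrong skeleton and destroy the stereocentre.
- Against: the final C–O reductive elimination from a secondary alkoxide on divalent palladium competes with β-hydride elimination. A5 is no easier to make than 9, and the acetal groups of A4 would have to be removed with acid next to the prenyl group.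
- Comparison: both plans use the C4a–H bond, but the chosen one closes the ring by a reaction type that is established for aryl propargyl ethers.

**Alternative 3:** Ring C is cut at C3=C4. Chromene A7 would come from diene A8 by ring-closing metathesis with the second-generation Grubbs catalyst RuCl2(=CHPh)(PCy3)(H2IMes).
- For: metathesis to 2H-chromenes is a very dependable ring closure, it is neutral, and it puts no positive charge near C2. In the reliability of the ring-forming event itself it is stronger than gold catalysis, and it reaches the same kind of chromene with the same reduction to follow.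
- Against: ring A must carry a vinyl group at C4a, which needs a further regiocontrolled C–C bond on a fully substituted ring and adds steps. The phenol to be etherified is then flanked by vinyl and prenyl groups, which makes the asymmetric allylic etherification that has to set C2 much harder.
- Against: the ruthenium carbene can also engage the prenyl group, and silyl ethers on ring B leave the C2–O bond ionisable.
- Comparison: the chosen plan reaches the same C3=C4 chromene from a C–H bond, takes both new ring carbons from 12, and needs ring A only as a phenol. The price is that the gold step must not racemise C2, which the pivalates are there to prevent.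

Key step: step 9

Assumption: the (R,R) antipode of the pybox ligand in step 8 is taken to deliver the (S)-ether 15; the sense of induction for this pair of partners has to be confirmed, and the mirror-image ligand is used if it proves opposite.

## Route

Step 1
Reactants: 1 5-methoxyresorcinol
Product: 2 3-methoxy-5-(triisopropylsilyloxy)phenol
Conditions: TIPSCl (1.0 equiv), imidazole, DMF, 0 °C to rt
Reagents that add atoms: triisopropylsilyl chloride, CC(C)[Si](Cl)(C(C)C)C(C)C
Why: Imidazole-promoted O-silylation of one of two equivalent phenols; 1 is symmetric, so the only issue is mono- versus bis-silylation, and recovered 1 and bis-silyl ether can be recycled. The triisopropylsilyl group survives butyllithium and screens both ring positions next to it in step 3.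

Step 2
Reactants: 2 3-methoxy-5-(triisopropylsilyloxy)phenol
Product: 3 triisopropyl[3-methoxy-5-(methoxymethoxy)phenoxy]silane
Conditions: MOMCl, i-Pr2NEt, CH2Cl2, 0 °C to rt
Reagents that add atoms: chloromethyl methyl ether, COCCl
Why: Standard O-alkylation of the remaining phenol to its methoxymethyl ether, which protects the future O1 and serves as the directing group for the metalation that follows.

Step 3
Reactants: 3 triisopropyl[3-methoxy-5-(methoxymethoxy)phenoxy]silane; 4 prenyl bromide
Product: 6 triisopropyl[3-methoxy-5-(methoxymethoxy)-4-(3-methylbut-2-enyl)phenoxy]silane, via [2-methoxy-6-(methoxymethoxy)-4-(triisopropylsilyloxy)phenyl]lithium 5 (not isolated)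
Conditions: n-BuLi, THF, 0 °C; CuBr·SMe2 (10 mol %), then 4, −78 °C to rt
Reagents that add atoms: none
Why: Directed ortho-metalation followed by copper-catalysed allylation: chelation guides butyllithium to the only carbon flanked by two coordinating oxygens (methoxymethoxy and methoxy), the two other ring positions being screened by the silyl ether. The aryl copper species formed from 5 couples with 4 at its primary carbon, so the prenyl group arrives unrearranged at the future C8.

Step 4
Reactants: 6 triisopropyl[3-methoxy-5-(methoxymethoxy)-4-(3-methylbut-2-enyl)phenoxy]silane
Product: 8 3-methoxy-5-(methoxymethoxy)-4-(3-methylbut-2-enyl)phenyl pivalate, via 3-methoxy-5-(methoxymethoxy)-4-(3-methylbut-2-enyl)phenol 7 (not isolated)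
Conditions: TBAF, THF, 0 °C; then PivCl, Et3N, 0 °C to rt
Reagents that add atoms: pivaloyl chloride, CC(C)(C)C(=O)Cl
Why: Fluoride cleaves the aryl silyl ether while the acetal and the alkene are inert, and the phenoxide of 7 is acylated in the same flask. The silyl ether needed for the lithiation is thus exchanged for the electron-withdrawing, base-cleavable pivalate wanted on the C5 oxygen from here on.

Step 5
Reactants: 8 3-methoxy-5-(methoxymethoxy)-4-(3-methylbut-2-enyl)phenyl pivalate
Product: 9 3-hydroxy-5-methoxy-4-(3-methylbut-2-enyl)phenyl pivalate
Conditions: conc. HCl (cat.), MeOH, rt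
Reagents that add atoms: none
Why: Acid-catalysed acetal exchange with methanol frees the phenol that becomes O1; the hindered aryl pivalate should not transesterify under these conditions. Short exposure at room temperature keeps the new phenol from adding across the neighbouring prenyl double bond.

Step 6
Reactants: 10 2,4-dihydroxybenzaldehyde
Product: 11 4-formyl-1,3-phenylene dipivalate
Conditions: PivCl, Et3N, DMAP (cat.), CH2Cl2, 0 °C to rt
Reagents that add atoms: pivaloyl chloride, CC(C)(C)C(=O)Cl
Why: DMAP-catalysed acylation of both phenols; the pivalates make ring B electron-poor for all later steps and are bulky enough to resist the Grignard reagent at low temperature and the amine and methanol of step 8.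

Step 7
Reactants: 11 4-formyl-1,3-phenylene dipivalate; 12 ethynylmagnesium bromide
Product: 14 rac-1-[2,4-bis(pivaloyloxy)phenyl]prop-2-ynyl pivalate, via bromomagnesium 1-[2,4-bis(pivaloyloxy)phenyl]prop-2-yn-1-olate 13 (not isolated)
Conditions: 12 (1.1 equiv), THF, −78 °C; then PivCl, DMAP (cat.), −78 to 0 °C
Reagents that add atoms: pivaloyl chloride, CC(C)(C)C(=O)Cl
Why: 1,2-Addition of an alkynyl Grignard reagent to the aldehyde, much faster at −78 °C than attack on the hindered aryl esters, followed by O-acylation of 13 in the flask. Trapping with the acyl group already on the ring means that a shift of the ortho pivaloyl group onto the alkoxide, followed by acylation of the freed phenoxide, gives the same 14. The carbinol centre forms racemic, which is all step 8 needs.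

Step 8
Reactants: 9 3-hydroxy-5-methoxy-4-(3-methylbut-2-enyl)phenyl pivalate; 14 rac-1-[2,4-bis(pivaloyloxy)phenyl]prop-2-ynyl pivalate
Product: 15 (S)-1-[2,4-bis(pivaloyloxy)phenyl]prop-2-ynyl 3-methoxy-2-(3-methylbut-2-enyl)-5-(pivaloyloxy)phenyl ether
Conditions: (CuOTf)2·C6H6 (2.5 mol %), (R,R)-Ph-pybox [2,6-bis((4R)-4-phenyl-4,5-dihydrooxazol-2-yl)pyridine] (6 mol %), i-Pr2NEt, MeOH, −20 °C
Reagents that add atoms: none
Why: Copper-catalysed enantioselective propargylic etherification of a propargylic ester with a phenol: the terminal alkyne forms a monovalent copper acetylide, loss of pivalate gives a copper allenylidene held by the tridentate chiral ligand, and the phenoxide of 9 adds to the γ-carbon on the open face. Both enantiomers of 14 converge on 15, and the ligand sets C2. The ring A pivalate lowers the nucleophilicity of the ring carbons so that oxygen is alkylated, and the ring B pivalates keep 14 from ionising without copper.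

Step 9
Reactants: 15 (S)-1-[2,4-bis(pivaloyloxy)phenyl]prop-2-ynyl 3-methoxy-2-(3-methylbut-2-enyl)-5-(pivaloyloxy)phenyl ether
Product: 16 (S)-2-[2,4-bis(pivaloyloxy)phenyl]-7-methoxy-8-(3-methylbut-2-enyl)-5-(pivaloyloxy)-2H-chromene
Conditions: Ph3PAuNTf2 (3 mol %), CH2Cl2, 0 °C, dark
Reagents that add atoms: none
Why: This is the cationic monovalent-gold-catalysed intramolecular hydroarylation that converts aryl propargyl ethers into 2H-chromenes. Ph3PAu+ coordinates the terminal alkyne, C4a of ring A attacks the terminal alkyne carbon anti to gold, and the arenium ion rearomatises by losing its proton, which cleaves the C3–Au bond and frees the catalyst. Ring C closes in the 6-endo-dig mode and C4–C4a is the only skeletal bond formed; 5-exo-dig closure is not expected, because a linear alkyne on the two-atom O1–C2 tether cannot bring its inner carbon to C4a without severe strain. No stereocentre is created, and C2 is retained because none of its bonds takes part. Site selectivity is fixed by the substrate: C8 carries the prenyl group, so C4a is the only free position ortho to O1, and it is activated by O1 and the C5 oxygen (ortho) and by the C7 methoxy group (para). Chemoselectivity over the prenyl double bond follows from ring size, since capture of the gold-bound alkyne by that alkene would need a seven- or eight-membered ring, and ring B cannot compete because its free ortho carbon is meta to both of its oxygens. Configurational integrity rests on the pivalates: the two on ring B destabilise a cation at C2 so that the C2–O1 bond does not ionise, and the mild, non-basic catalyst at 0 °C gives the thermal propargyl Claisen pathway, whose achiral intermediate would erase C2, no chance to compete.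

Step 10
Reactants: 16 (S)-2-[2,4-bis(pivaloyloxy)phenyl]-7-methoxy-8-(3-methylbut-2-enyl)-5-(pivaloyloxy)-2H-chromene
Product: 17 (S)-2-[2,4-bis(pivaloyloxy)phenyl]-7-methoxy-8-(3-methylbut-2-enyl)-5-(pivaloyloxy)chroman
Conditions: 2-O2NC6H4SO2NHNH2 (excess), Et3N, CH2Cl2, rt
Reagents that add atoms: none
Why: Diimide reduction: diimide released from the sulfonylhydrazide transfers two hydrogens in a concerted syn fashion, and its rate drops sharply with alkene substitution, so the cis-disubstituted styrenic C3=C4 bond is saturated while the trisubstituted prenyl alkene is left. No metal is present, so the benzylic, allylic C2–O1 bond is not hydrogenolysed and C2 keeps its configuration.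

Step 11
Reactants: 17 (S)-2-[2,4-bis(pivaloyloxy)phenyl]-7-methoxy-8-(3-methylbut-2-enyl)-5-(pivaloyloxy)chroman
Product: 18 (S)-2-(2,4-dihydroxyphenyl)-7-methoxy-8-(3-methylbut-2-enyl)chroman-5-ol (CNP0115018.1)
Conditions: K2CO3 (cat.), degassed MeOH, 0 °C to rt, argon; aq. NH4Cl
Reagents that add atoms: none
Why: Base-catalysed transesterification of the three aryl pivalates with methanol; phenoxides are good leaving groups, so carbonate in methanol suffices and the methyl ether, the ring ether and the prenyl group are untouched. Working cold, under argon and for the shortest time needed limits air oxidation and phenoxide-assisted opening of the C2–O1 bond, so 18 should be obtained with C2 still (S).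

## Compound list

1 | 5-methoxyresorcinol | COc1cc(O)cc(O)c1 | starting material
2 | 3-methoxy-5-(triisopropylsilyloxy)phenol | COc1cc(O)cc(O[Si](C(C)C)(C(C)C)C(C)C)c1 | intermediate
3 | triisopropyl[3-methoxy-5-(methoxymethoxy)phenoxy]silane | COCOc1cc(OC)cc(O[Si](C(C)C)(C(C)C)C(C)C)c1 | intermediate
4 | prenyl bromide (1-bromo-3-methylbut-2-ene) | CC(C)=CCBr | starting material
5 | [2-methoxy-6-(methoxymethoxy)-4-(triisopropylsilyloxy)phenyl]lithium | [Li]c1c(OC)cc(O[Si](C(C)C)(C(C)C)C(C)C)cc1OCOC | intermediate
6 | triisopropyl[3-methoxy-5-(methoxymethoxy)-4-(3-methylbut-2-enyl)phenoxy]silane | COCOc1cc(O[Si](C(C)C)(C(C)C)C(C)C)cc(OC)c1CC=C(C)C | intermediate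
7 | 3-methoxy-5-(methoxymethoxy)-4-(3-methylbut-2-enyl)phenol (present as its tetrabutylammonium phenoxide) | COCOc1cc(O)cc(OC)c1CC=C(C)C | intermediate
8 | 3-methoxy-5-(methoxymethoxy)-4-(3-methylbut-2-enyl)phenyl pivalate | COCOc1cc(OC(=O)C(C)(C)C)cc(OC)c1CC=C(C)C | intermediate
9 | 3-hydroxy-5-methoxy-4-(3-methylbut-2-enyl)phenyl pivalate | COc1cc(OC(=O)C(C)(C)C)cc(O)c1CC=C(C)C | intermediate
10 | 2,4-dihydroxybenzaldehyde | O=Cc1ccc(O)cc1O | starting material
11 | 4-formyl-1,3-phenylene dipivalate | O=Cc1ccc(OC(=O)C(C)(C)C)cc1OC(=O)C(C)(C)C | intermediate
12 | ethynylmagnesium bromide | C#C[Mg]Br | starting material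
13 | bromomagnesium 1-[2,4-bis(pivaloyloxy)phenyl]prop-2-yn-1-olate | C#CC(O[Mg]Br)c1ccc(OC(=O)C(C)(C)C)cc1OC(=O)C(C)(C)C | intermediate
14 | rac-1-[2,4-bis(pivaloyloxy)phenyl]prop-2-ynyl pivalate | C#CC(OC(=O)C(C)(C)C)c1ccc(OC(=O)C(C)(C)C)cc1OC(=O)C(C)(C)C | intermediate
15 | (S)-1-[2,4-bis(pivaloyloxy)phenyl]prop-2-ynyl 3-methoxy-2-(3-methylbut-2-enyl)-5-(pivaloyloxy)phenyl ether | COc1cc(OC(=O)C(C)(C)C)cc(c1CC=C(C)C)O[C@H](c1ccc(OC(=O)C(C)(C)C)cc1OC(=O)C(C)(C)C)C#C | intermediate
16 | (S)-2-[2,4-bis(pivaloyloxy)phenyl]-7-methoxy-8-(3-methylbut-2-enyl)-5-(pivaloyloxy)-2H-chromene | COc1cc(OC(=O)C(C)(C)C)c2c(c1CC=C(C)C)O[C@H](c1ccc(OC(=O)C(C)(C)C)cc1OC(=O)C(C)(C)C)C=C2 | intermediate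
17 | (S)-2-[2,4-bis(pivaloyloxy)phenyl]-7-methoxy-8-(3-methylbut-2-enyl)-5-(pivaloyloxy)chroman | COc1cc(OC(=O)C(C)(C)C)c2c(c1CC=C(C)C)O[C@H](c1ccc(OC(=O)C(C)(C)C)cc1OC(=O)C(C)(C)C)CC2 | intermediate
18 | (S)-2-(2,4-dihydroxyphenyl)-7-methoxy-8-(3-methylbut-2-enyl)chroman-5-ol | COc1cc(O)c2c(c1CC=C(C)C)O[C@H](c1ccc(O)cc1O)CC2 | target

## Step count and least certain steps

Total step count: 11. Longest linear sequence: 9 steps (steps 1 to 5 and 8 to 11, from 1); the ring B branch (steps 6 and 7) joins at step 8.

**Step 9 (key step).**
- Most likely failure: loss of enantiopurity at C2. The C2–O1 bond is allylic to nothing yet but benzylic and attached to an aryloxy group, so gold acting as a Lewis acid, or traces of HNTf2, could ionise it; a drift into the sigmatropic pathway would have the same effect. The product is a 2-aryl-2H-chromene, which can also racemise by light-induced electrocyclic ring opening, hence the dark and the immediate reduction.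
- Less likely failure: capture of the activated alkyne by the prenyl double bond.
- Fallback, from 15 back to 16: replace metal catalysis by an iodonium-triggered 6-endo cyclisation (I2, NaHCO3, MeNO2, rt, dark). Iodine adds only reversibly to the prenyl alkene but irreversibly where the arene traps the iodonium ion of the alkyne. This should give (R)-2-[2,4-bis(pivaloyloxy)phenyl]-3-iodo-7-methoxy-8-(3-methylbut-2-enyl)-5-(pivaloyloxy)-2H-chromene F1, which has the same spatial arrangement at C2 as 16; the descriptor changes only because iodine raises the rank of C3. Reduction of the vinyl iodide with Bu3SnH and the zerovalent palladium complex Pd(PPh3)4 then gives 16.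

**Step 8.**
- Most likely failure: alkylation at a ring carbon of 9 instead of at oxygen, a path open to electron-rich phenols. The ortho-prenyl phenol is also hindered and may react slowly enough for solvent methanol to intercept the copper allenylidene, and the ortho-acyloxy group on the electrophile may lower the enantioselectivity.
- Fallback, from 11 and 9 back to 15: make C2 as an alcohol and invert it. Addition of the zinc acetylide from trimethylsilylacetylene and Me2Zn, with the antipode of a chiral bis-prolinol phenol ligand that gives the required alcohol, should furnish (S)-1-[2,4-bis(pivaloyloxy)phenyl]-3-(trimethylsilyl)prop-2-yn-1-ol F2. A Mitsunobu reaction of F2 with 9 (PPh3, DIAD, toluene, 0 °C) proceeds with inversion to (R)-1-[2,4-bis(pivaloyloxy)phenyl]-3-(trimethylsilyl)prop-2-ynyl 3-methoxy-2-(3-methylbut-2-enyl)-5-(pivaloyloxy)phenyl ether F3. C-Desilylation with TBAF buffered by AcOH at 0 °C gives 15; the change from (R) in F3 to (S) in 15 reflects only the lower rank of the ethynyl group once silicon is gone.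

**Step 7.**
- Most likely failure: in 13 the ortho pivaloyl group can shift to the alkoxide, and the resulting ortho-phenoxide can expel the benzylic pivalate to give an ortho-quinone methide, which would consume a second equivalent of 12. Attack of 12 on the aryl esters on warming is a lesser concern.
- Fallback, from 11 back to 14: use a zinc acetylide, whose covalent zinc alkoxide does not transfer acyl groups. Trimethylsilylacetylene, Me2Zn and a racemic amino alcohol ligand in toluene should give rac-1-[2,4-bis(pivaloyloxy)phenyl]-3-(trimethylsilyl)prop-2-yn-1-ol F4. Acylation under neutral conditions (PivCl, pyridine, DMAP) gives rac-1-[2,4-bis(pivaloyloxy)phenyl]-3-(trimethylsilyl)prop-2-ynyl pivalate F5, and buffered TBAF (AcOH, 0 °C) removes the silyl group to give 14.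

**Step 10.**
- Most likely failure: incomplete reduction, because diimide disproportionates faster than it reduces a hindered styrenic alkene; forcing the reaction with a large excess could then begin to saturate the prenyl group.
- Fallback, from 16 back to 17: homogeneous hydrogenation with H2 and RhCl(PPh3)3 in benzene–ethanol at rt. This catalyst also discriminates by alkene substitution and does not hydrogenolyse benzylic ethers; no new compound is involved.

**Step 11.**
- Most likely failure: partial epimerisation at C2. Once ring B carries phenoxides ortho and para to C2, reversible expulsion of the ring A phenoxide through a quinone methide becomes possible in a protic basic medium; air oxidation of the electron-rich phenoxides is the second concern.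
- Fallback, from 17 back to 18: reductive cleavage of the esters with i-Bu2AlH in CH2Cl2 at −78 °C, followed by work-up with aqueous potassium sodium tartrate. The phenols are then held as aluminium phenoxides in an aprotic medium until they are protonated; no new compound is involved.

## Further compounds

F1 | step 9 | (R)-2-[2,4-bis(pivaloyloxy)phenyl]-3-iodo-7-methoxy-8-(3-methylbut-2-enyl)-5-(pivaloyloxy)-2H-chromene | COc1cc(OC(=O)C(C)(C)C)c2c(c1CC=C(C)C)O[C@H](c1ccc(OC(=O)C(C)(C)C)cc1OC(=O)C(C)(C)C)C(I)=C2
F2 | step 8 | (S)-1-[2,4-bis(pivaloyloxy)phenyl]-3-(trimethylsilyl)prop-2-yn-1-ol | O[C@@H](c1ccc(OC(=O)C(C)(C)C)cc1OC(=O)C(C)(C)C)C#C[Si](C)(C)C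
F3 | step 8 | (R)-1-[2,4-bis(pivaloyloxy)phenyl]-3-(trimethylsilyl)prop-2-ynyl 3-methoxy-2-(3-methylbut-2-enyl)-5-(pivaloyloxy)phenyl ether | COc1cc(OC(=O)C(C)(C)C)cc(c1CC=C(C)C)O[C@H](c1ccc(OC(=O)C(C)(C)C)cc1OC(=O)C(C)(C)C)C#C[Si](C)(C)C
F4 | step 7 | rac-1-[2,4-bis(pivaloyloxy)phenyl]-3-(trimethylsilyl)prop-2-yn-1-ol | OC(c1ccc(OC(=O)C(C)(C)C)cc1OC(=O)C(C)(C)C)C#C[Si](C)(C)C
F5 | step 7 | rac-1-[2,4-bis(pivaloyloxy)phenyl]-3-(trimethylsilyl)prop-2-ynyl pivalate | CC(C)(C)C(=O)OC(c1ccc(OC(=O)C(C)(C)C)cc1OC(=O)C(C)(C)C)C#C[Si](C)(C)C
F0 | step 10 | none | none
F0 | step 11 | none | none
A1 | alternative 1 | (S)-5-(tert-butyldimethylsilyloxy)-2-[4-(tert-butyldimethylsilyloxy)-2-hydroxyphenyl]-7-methoxy-8-(3-methylbut-2-enyl)chroman | COc1cc(O[Si](C)(C)C(C)(C)C)c2c(c1CC=C(C)C)O[C@H](c1ccc(O[Si](C)(C)C(C)(C)C)cc1O)CC2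
A2 | alternative 1 | 3-(tert-butyldimethylsilyloxy)-2-(hydroxymethyl)-5-methoxy-6-(3-methylbut-2-enyl)phenol | COc1cc(O[Si](C)(C)C(C)(C)C)c(CO)c(O)c1CC=C(C)C
A3 | alternative 1 | 5-(tert-butyldimethylsilyloxy)-2-vinylphenol | C=Cc1ccc(O[Si](C)(C)C(C)(C)C)cc1O
A4 | alternative 2 | (S)-2-[2,4-bis(methoxymethoxy)phenyl]-7-methoxy-5-(methoxymethoxy)-8-(3-methylbut-2-enyl)chroman | COc1cc(OCOC)c2c(c1CC=C(C)C)O[C@H](c1ccc(OCOC)cc1OCOC)CC2
A5 | alternative 2 | 1-iodo-3-methoxy-5-(methoxymethoxy)-2-(3-methylbut-2-enyl)benzene | COc1cc(OCOC)cc(I)c1CC=C(C)C
A6 | alternative 2 | (S)-2-[2,4-bis(methoxymethoxy)phenyl]oxetane | O1[C@H](c2ccc(OCOC)cc2OCOC)CC1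
A7 | alternative 3 | (S)-2-[2,4-bis(tert-butyldimethylsilyloxy)phenyl]-5-(tert-butyldimethylsilyloxy)-7-methoxy-8-(3-methylbut-2-enyl)-2H-chromene | COc1cc(O[Si](C)(C)C(C)(C)C)c2c(c1CC=C(C)C)O[C@H](c1ccc(O[Si](C)(C)C(C)(C)C)cc1O[Si](C)(C)C(C)(C)C)C=C2
A8 | alternative 3 | (S)-1-[2,4-bis(tert-butyldimethylsilyloxy)phenyl]allyl 3-(tert-butyldimethylsilyloxy)-5-methoxy-6-(3-methylbut-2-enyl)-2-vinylphenyl ether | COc1cc(O[Si](C)(C)C(C)(C)C)c(C=C)c(c1CC=C(C)C)O[C@H](c1ccc(O[Si](C)(C)C(C)(C)C)cc1O[Si](C)(C)C(C)(C)C)C=C
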